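**Plan**

1. The target is (R)-1-(3,5-dihydroxyphenyl)tridecan-2-yl acetate, numbered C1 (benzylic CH2), C2 (acetoxy stereocenter), C3–C13. The retrosynthesis cuts C6–C7 first (mixed Kolbe electrolysis of octanoic acid with an (R)-6-acetoxy-7-arylheptanoic acid, both carboxyl carbons leaving as CO2). It then takes the C2–O bond back to a ring C–C bond (Baeyer–Villiger: oxepan-2-one from a 2-benzylcyclohexanone), and last cuts C1–C2 (α-benzylation of cyclohexanone).
2. The anodic coupling is possible because C6 and C7 lie in an unbranched, heteroatom-free polymethylene run: C3–C6 separate the bond from the acetoxy carbon C2, and C7–C13 is a plain n-heptyl group. Both halves are therefore unstabilised primary alkyl radicals that couple instead of being oxidised further. The only anodically sensitive part, the resorcinol ring, goes through the electrolysis with both phenolic oxygens acetylated.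
3. Forward order: cyclohexanone → RAMP hydrazone → benzylation at the ring α-carbon → ketone → Baeyer–Villiger to the seven-membered lactone → debenzylation → ring opening and peracetylation → Kolbe coupling with octanoic acid → removal of the two aryl acetates. The lactone is a temporary ring: it supplies C2–C6 and puts the carboxyl carbon on C6. The benzene ring is bought.
4. Stereochemistry: the single stereocenter C2 is set as the α-carbon of cyclohexanone by auxiliary-controlled azaenolate alkylation (RAMP). It passes into the lactone with retention in the Baeyer–Villiger migration and lies four carbons from the radical centre in the key step.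

Key step: step 7

Remark: the C=N geometry of hydrazone 6 is left unspecified because it has no influence on the ketone obtained from it. The R sense of induction with RAMP is taken from the accepted azaenolate model (the S auxiliary gives S with a benzylic electrophile).

**Route**

Step 1
Reactants: 1 cyclohexanone; 2 RAMP, (R)-1-amino-2-(methoxymethyl)pyrrolidine
Product: 3 cyclohexanone RAMP hydrazone, (R)-N-cyclohexylidene-2-(methoxymethyl)pyrrolidin-1-amine
Conditions: neat, 60 °C, Ar (or cyclohexane, reflux, Dean–Stark)
Reagents that add atoms: none
Why: Hydrazone formation between a ketone and an N,N-dialkylhydrazine is driven by loss of water and installs the chiral auxiliary; no stereocenter is formed.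

Step 2
Reactants: 3 cyclohexanone RAMP hydrazone; 4 3,5-bis(benzyloxy)benzyl bromide
Product: 6 RAMP hydrazone of (R)-2-[3,5-bis(benzyloxy)benzyl]cyclohexanone, via lithium azaenolate 5 (not isolated)
Conditions: LDA (1.05 equiv), THF, 0 °C; then 4, −100 °C → rt
Reagents that add atoms: none
Why: RAMP-hydrazone (azaenolate) alkylation: the lithium-chelated azaenolate of fixed geometry exposes one face of the ring α-carbon to the reactive benzylic bromide, and with the (R)-auxiliary and a benzylic electrophile the established sense of induction should set the new ring stereocenter as R.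

Step 3
Reactants: 6 RAMP hydrazone of (R)-2-[3,5-bis(benzyloxy)benzyl]cyclohexanone
Product: 7 (R)-2-[3,5-bis(benzyloxy)benzyl]cyclohexanone
Conditions: sat. aq. oxalic acid, Et2O, rt (two phases)
Reagents that add atoms: water, O
Why: Mild two-phase acidic hydrazone hydrolysis should free the ketone without enolising the α-stereocenter, the auxiliary passing into the aqueous phase as its oxalate for recovery and the benzyl ethers staying untouched.

Step 4
Reactants: 7 (R)-2-[3,5-bis(benzyloxy)benzyl]cyclohexanone
Product: 8 (R)-7-[3,5-bis(benzyloxy)benzyl]oxepan-2-one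
Conditions: mCPBA, NaHCO3, CH2Cl2, 0 °C → rt
Reagents that add atoms: mCPBA (3-chloroperoxybenzoic acid), OOC(=O)c1cccc(Cl)c1
Why: Baeyer–Villiger oxidation: the more substituted α-carbon migrates to oxygen with retention, so the ring stereocenter becomes the carbinol carbon C2 with R configuration, and the bicarbonate buffer should prevent acid-catalysed epimerisation of the ketone.

Step 5
Reactants: 8 (R)-7-[3,5-bis(benzyloxy)benzyl]oxepan-2-one
Product: 9 (R)-7-(3,5-dihydroxybenzyl)oxepan-2-one
Conditions: H2 (1 atm), 10% Pd/C, EtOAc, rt
Reagents that add atoms: none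
Why: Hydrogenolysis should remove the two aryl benzyl ethers, while the lactone C–O bond, one carbon removed from the ring and so not benzylic, stays.

Step 6
Reactants: 9 (R)-7-(3,5-dihydroxybenzyl)oxepan-2-one
Product: 12 (R)-6-acetoxy-7-(3,5-diacetoxyphenyl)heptanoic acid, via hydroxy acid 10 (not isolated), via mixed anhydride 11 (not isolated)
Conditions: KOH (3.5 equiv), THF–H2O, 0 °C → rt, Ar; evaporate; Ac2O (excess), pyridine, DMAP (cat.), 0 °C → rt; then H2O, rt; 1 M HCl work-up
Reagents that add atoms: potassium hydroxide, [K+].[OH-]; acetic anhydride, CC(=O)OC(C)=O; water, O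
Why: Lactone saponification followed by exhaustive O-acetylation should convert both phenols and the secondary alcohol into acetates in one operation, the fast DMAP-catalysed acetylation outrunning re-closure of the seven-membered ring and the mixed anhydride at the carboxyl group being hydrolysed by the water quench; the stereocenter is not involved.

Step 7
Reactants: 12 (R)-6-acetoxy-7-(3,5-diacetoxyphenyl)heptanoic acid; 13 octanoic acid
Product: 14 (R)-1-(3,5-diacetoxyphenyl)tridecan-2-yl acetate
Conditions: 12 (1 equiv), 13 (8 equiv), KOH (5 mol% of total acid), MeOH, Pt(+)/Pt(−), undivided cell, constant current ca. 0.25 A cm−2, 10–20 °C, stopped while the bulk is still acidic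
Reagents that add atoms: none
Why: At the platinum anode under high current density both carboxylates are oxidised to acyloxy radicals that lose CO2 at once, and the n-heptyl radical and the primary 5-acetoxy-6-arylhexyl radical, formed at high concentration in the layer at the electrode, combine to form the C6–C7 bond while protons are reduced to H2 at the cathode. The closest known reaction type is the mixed (crossed) Kolbe electrolysis of two unbranched alkanoic acids, which tolerates ester and acetoxy groups placed well away from the carboxyl group. No ring is closed and no stereocenter is created; C2 lies four carbons from the radical centre and bimolecular coupling at the electrode should outrun a 1,5-hydrogen shift, so its configuration is kept. The step needs cross-coupling over homo-coupling, which the eightfold excess of cheap octanoic acid secures for the valuable partner, the by-product tetradecane being a hydrocarbon that silica removes. It needs radical coupling and not further oxidation to a cation, which is secured by both radicals being primary and free of α-substituents, by smooth platinum, high current density and weakly acidic methanol. It needs the arene and the esters to survive, which is why the phenols are carried as acetates (the ring should then be no easier to oxidise than a plain alkylbenzene, a group that survives Kolbe conditions when remote from the carboxyl group) and why the cell is kept cool and never allowed to turn basic.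

Step 8
Reactants: 14 (R)-1-(3,5-diacetoxyphenyl)tridecan-2-yl acetate
Product: 15 (R)-1-(3,5-dihydroxyphenyl)tridecan-2-yl acetate
Conditions: N2H4·H2O (2.2 equiv), THF, 0 °C → rt
Reagents that add atoms: none
Why: Chemoselective hydrazinolysis (aminolysis of activated esters): aryl acetates, with a phenoxide leaving group, react far faster with hydrazine than the unactivated secondary alkyl acetate, so only the two phenolic acetates should be removed and the C2 acetate and its configuration should stay.

**Compound list**

1 | cyclohexanone | O=C1CCCCC1 | starting material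
2 | RAMP, (R)-1-amino-2-(methoxymethyl)pyrrolidine | COC[C@H]1CCCN1N | starting material
3 | cyclohexanone RAMP hydrazone, (R)-N-cyclohexylidene-2-(methoxymethyl)pyrrolidin-1-amine | COC[C@H]1CCCN1N=C1CCCCC1 | intermediate
4 | 3,5-bis(benzyloxy)benzyl bromide | BrCc1cc(OCc2ccccc2)cc(OCc2ccccc2)c1 | starting material
5 | lithium azaenolate of 3 (N-lithiated, C=C in the six-membered ring) | COC[C@H]1CCCN1N([Li])C1=CCCCC1 | intermediate
6 | RAMP hydrazone of (R)-2-[3,5-bis(benzyloxy)benzyl]cyclohexanone, (R)-N-[(R)-2-[3,5-bis(benzyloxy)benzyl]cyclohexylidene]-2-(methoxymethyl)pyrrolidin-1-amine (C=N geometry not specified) | COC[C@H]1CCCN1N=C1CCCC[C@@H]1Cc1cc(OCc2ccccc2)cc(OCc2ccccc2)c1 | intermediate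
7 | (R)-2-[3,5-bis(benzyloxy)benzyl]cyclohexanone | O=C1CCCC[C@@H]1Cc1cc(OCc2ccccc2)cc(OCc2ccccc2)c1 | intermediate
8 | (R)-7-[3,5-bis(benzyloxy)benzyl]oxepan-2-one | O=C1CCCC[C@H](Cc2cc(OCc3ccccc3)cc(OCc3ccccc3)c2)O1 | intermediate
9 | (R)-7-(3,5-dihydroxybenzyl)oxepan-2-one | O=C1CCCC[C@H](Cc2cc(O)cc(O)c2)O1 | intermediate
10 | (R)-7-(3,5-dihydroxyphenyl)-6-hydroxyheptanoic acid (in the flask as its potassium salt) | OC(=O)CCCC[C@@H](O)Cc1cc(O)cc(O)c1 | intermediate
11 | acetic (R)-6-acetoxy-7-(3,5-diacetoxyphenyl)heptanoic anhydride | CC(=O)OC(=O)CCCC[C@@H](OC(C)=O)Cc1cc(OC(C)=O)cc(OC(C)=O)c1 | intermediate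
12 | (R)-6-acetoxy-7-(3,5-diacetoxyphenyl)heptanoic acid | OC(=O)CCCC[C@@H](OC(C)=O)Cc1cc(OC(C)=O)cc(OC(C)=O)c1 | intermediate
13 | octanoic acid | CCCCCCCC(O)=O | starting material
14 | (R)-1-(3,5-diacetoxyphenyl)tridecan-2-yl acetate | CCCCCCCCCCC[C@H](Cc1cc(OC(C)=O)cc(OC(C)=O)c1)OC(C)=O | intermediate
15 | (R)-1-(3,5-dihydroxyphenyl)tridecan-2-yl acetate | CCCCCCCCCCC[C@H](Cc1cc(O)cc(O)c1)OC(C)=O | target

**Step count and risks**

Total step count: 8. Longest linear sequence: 8 steps (1 → 15); octanoic acid 13 enters at step 7 without prior steps.

Steps most likely to fail: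

Step 7. The risks are anodic oxidation of the aromatic ring competing with carboxylate oxidation, methanolysis of the aryl acetates by base formed at the cathode, and statistical loss to homo-coupling. The fallback keeps the same bond but forms it reductively at the cathode, sets out from 12 and comes back at 14. Acid 12 would be esterified with N-hydroxyphthalimide (DIC, DMAP cat., CH2Cl2) to the redox-active ester 1,3-dioxoisoindolin-2-yl (R)-6-acetoxy-7-(3,5-diacetoxyphenyl)heptanoate F1. Octanoic acid 13 would be converted in the same way into 1,3-dioxoisoindolin-2-yl octanoate F2. F1 and F2 (3 equiv) would then be joined by nickel-electrocatalytic doubly decarboxylative C(sp3)–C(sp3) coupling (NiCl2·6H2O, 2,2':6',2''-terpyridine, NaI, DMF, sacrificial Zn anode, RVC cathode, constant current, rt) to give 14. No oxidising potential and no methanol are involved.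

Step 8. The risks are loss of the secondary acetate together with the aryl acetates, or incomplete cleavage of the second aryl acetate. The fallback sets out from 14 and comes back at 15. Exhaustive methanolysis (K2CO3, MeOH) would give (R)-5-(2-hydroxytridecyl)benzene-1,3-diol F3. Phenol-selective benzylation (BnBr, K2CO3, acetone; carbonate does not deprotonate the alcohol) would give (R)-1-[3,5-bis(benzyloxy)phenyl]tridecan-2-ol F4. Acetylation (Ac2O, pyridine, DMAP) would give (R)-1-[3,5-bis(benzyloxy)phenyl]tridecan-2-yl acetate F5. Hydrogenolysis (H2, Pd/C, EtOAc), which cannot touch an alkyl acetate, would give 15.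

Step 6. The risks are re-closure of the seven-membered lactone through the activated carboxyl group before the secondary hydroxyl is acetylated, air oxidation of the resorcinolate, and partial loss of aryl acetates while the mixed anhydride is hydrolysed. The fallback sets out from 8 (phenols still benzylated) and comes back at 12; at no stage does a free secondary hydroxyl meet an activated carboxyl group.
- Saponification (KOH, THF–H2O) would give potassium (R)-7-[3,5-bis(benzyloxy)phenyl]-6-hydroxyheptanoate F6.
- O-Alkylation of the carboxylate (BnBr, DMF) would give benzyl (R)-7-[3,5-bis(benzyloxy)phenyl]-6-hydroxyheptanoate F7.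
- Acetylation (Ac2O, pyridine, DMAP) would give benzyl (R)-6-acetoxy-7-[3,5-bis(benzyloxy)phenyl]heptanoate F8.
- One hydrogenolysis (H2, Pd/C, EtOAc) would remove all three benzyl groups to give (R)-6-acetoxy-7-(3,5-dihydroxyphenyl)heptanoic acid F9.
- Acetylation of the phenols (Ac2O, pyridine; then water, passing through 11) would give 12.

**Further compounds**

F1 | step 7 | 1,3-dioxoisoindolin-2-yl (R)-6-acetoxy-7-(3,5-diacetoxyphenyl)heptanoate | O=C1c2ccccc2C(=O)N1OC(=O)CCCC[C@@H](OC(C)=O)Cc1cc(OC(C)=O)cc(OC(C)=O)c1
F2 | step 7 | 1,3-dioxoisoindolin-2-yl octanoate | CCCCCCCC(=O)ON1C(=O)c2ccccc2C1=O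
F3 | step 8 | (R)-5-(2-hydroxytridecyl)benzene-1,3-diol | CCCCCCCCCCC[C@@H](O)Cc1cc(O)cc(O)c1
F4 | step 8 | (R)-1-[3,5-bis(benzyloxy)phenyl]tridecan-2-ol | CCCCCCCCCCC[C@@H](O)Cc1cc(OCc2ccccc2)cc(OCc2ccccc2)c1
F5 | step 8 | (R)-1-[3,5-bis(benzyloxy)phenyl]tridecan-2-yl acetate | CCCCCCCCCCC[C@H](Cc1cc(OCc2ccccc2)cc(OCc2ccccc2)c1)OC(C)=O
F6 | step 6 | potassium (R)-7-[3,5-bis(benzyloxy)phenyl]-6-hydroxyheptanoate | [K+].[O-]C(=O)CCCC[C@@H](O)Cc1cc(OCc2ccccc2)cc(OCc2ccccc2)c1
F7 | step 6 | benzyl (R)-7-[3,5-bis(benzyloxy)phenyl]-6-hydroxyheptanoate | O=C(CCCC[C@@H](O)Cc1cc(OCc2ccccc2)cc(OCc2ccccc2)c1)OCc1ccccc1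
F8 | step 6 | benzyl (R)-6-acetoxy-7-[3,5-bis(benzyloxy)phenyl]heptanoate | O=C(CCCC[C@@H](OC(C)=O)Cc1cc(OCc2ccccc2)cc(OCc2ccccc2)c1)OCc1ccccc1
F9 | step 6 | (R)-6-acetoxy-7-(3,5-dihydroxyphenyl)heptanoic acid | OC(=O)CCCC[C@@H](OC(C)=O)Cc1cc(O)cc(O)c1
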